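**Strategy.** The bicyclic core is disconnected at C1–C8a of the pyran ring (1H-isochromene numbering). In the key step a methoxymethyl ether on O2 is ionised to the oxocarbenium ion O2=C1H2, which is captured intramolecularly by C8a of a C8 silyl enol ether (Mukaiyama-type silyl enol ether Prins closure), forming the pyran ring regiospecifically in one operation. It exploits that C7 is quaternary, so the C8 ketone can enolise only towards C8a, and that O2 lies 1,6 to C8a, so only the six-membered ring can form. The precursor is a monocyclic cyclohexenyl silyl ether carrying the C4–C3(OMOM)–propenyl chain at C4a; both ring double bonds, the epoxide and the orsellinate follow.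

Key step: step 9

Remark on the chemistry: atoms are numbered as in 1H-isochromene (C1, O2, C3, C4, C4a, C5–C8, C8a; side chain C1′–C3′); TBS = tert-butyldimethylsilyl, MOM = methoxymethyl; a ketoreductase with the (2R,3R) selectivity needed in step 2 is assumed to be available from a commercial screening panel.

**Step 1**
Reactants: 1 2-methylcyclohexane-1,3-dione
Product: 2 2-hydroxy-2-methylcyclohexane-1,3-dione
Conditions: dimethyldioxirane, acetone, 0 °C
Reagents that add atoms: dimethyldioxirane, CC1(C)OO1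
Why: dioxirane α-hydroxylation of the enol of a 2-alkyl-1,3-dione (electrophilic oxygen transfer) should give the tertiary α-ketol, which is achiral because both carbonyl arms are identical.

**Step 2**
Reactants: 2 2-hydroxy-2-methylcyclohexane-1,3-dione
Product: 3 (2R,3R)-2,3-dihydroxy-2-methylcyclohexan-1-one
Conditions: ketoreductase (KRED, NADPH-dependent), NADP+ (cat.), iPrOH, KH2PO4/K2HPO4 buffer pH 7.0, 30 °C
Reagents that add atoms: none
Why: enzymatic desymmetrisation of a prochiral 2,2-disubstituted 1,3-dione by a ketoreductase should set C7 (choice of the enantiotopic carbonyl) and C6 (hydride face) together under control of the active site, giving the cis-diol.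

**Step 3**
Reactants: 3 (2R,3R)-2,3-dihydroxy-2-methylcyclohexan-1-one
Product: 4 (2R,3R)-2,3-bis(TBSO)-2-methylcyclohexan-1-one
Conditions: TBSOTf (2.5 equiv), 2,6-lutidine, CH2Cl2, −78 → 0 °C
Reagents that add atoms: tert-butyldimethylsilyl trifluoromethanesulfonate, CC(C)(C)[Si](C)(C)OS(=O)(=O)C(F)(F)F
Why: silylation with the silyl triflate and a hindered pyridine base should protect the secondary and the tertiary hydroxyl alike; no stereocentre is touched.

**Step 4**
Reactants: 4 (2R,3R)-2,3-bis(TBSO)-2-methylcyclohexan-1-one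
Product: 5 (5R,6R)-5,6-bis(TBSO)-6-methylcyclohex-2-en-1-one
Conditions: IBX (1.5 equiv), DMSO, 65 °C
Reagents that add atoms: none
Why: IBX dehydrogenation of a ketone to the enone should be regiospecific because the only α-hydrogens lie on the CH2 remote from the quaternary carbon.

**Step 5**
Reactants: 6 pent-3-yn-2-one
Product: 7 tert-butyldimethyl(pent-1-en-3-yn-2-yloxy)silane
Conditions: TBSOTf, Et3N, CH2Cl2, 0 °C
Reagents that add atoms: tert-butyldimethylsilyl trifluoromethanesulfonate, CC(C)(C)[Si](C)(C)OS(=O)(=O)C(F)(F)F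
Why: soft enolisation (silyl triflate and amine) can take place only at the methyl group, the other side of the carbonyl being an alkyne, and should give the 2-silyloxy enyne.

**Step 6**
Reactants: 5 (5R,6R)-5,6-bis(TBSO)-6-methylcyclohex-2-en-1-one; 7 tert-butyldimethyl(pent-1-en-3-yn-2-yloxy)silane
Product: 8 1-[(4R,5R)-3,4,5-tris(TBSO)-4-methylcyclohex-2-en-1-yl]pent-3-yn-2-one
Conditions: HNTf2 (2 mol%), CH2Cl2, −78 °C
Reagents that add atoms: none
Why: Mukaiyama–Michael addition under silylium catalysis should join the enol carbon of 7 to the unsubstituted β-carbon of 5 with silyl transfer to O8, delivering the C8 enol silane regiodefined; an alkynyl ketone donor cannot enter a competing [4+2] cycloaddition, and the uncontrolled C4a centre is erased in step 10.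

**Step 7**
Reactants: 8 1-[(4R,5R)-3,4,5-tris(TBSO)-4-methylcyclohex-2-en-1-yl]pent-3-yn-2-one
Product: 9 (E)-1-[(4R,5R)-3,4,5-tris(TBSO)-4-methylcyclohex-2-en-1-yl]pent-3-en-2-ol
Conditions: NaAlH2(OCH2CH2OMe)2, THF, −78 °C → rt; aq. KNaC4H4O6
Reagents that add atoms: none
Why: hydride 1,2-reduction of the ynone followed by alkoxide-directed trans-hydroalumination of the propargylic alkoxide should give the E-allylic alcohol, silyl ethers and the enol silane being inert; the carbinol centre forms as a mixture that is erased in step 11.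

**Step 8**
Reactants: 9 (E)-1-[(4R,5R)-3,4,5-tris(TBSO)-4-methylcyclohex-2-en-1-yl]pent-3-en-2-ol
Product: 10 (E)-2-(methoxymethoxy)-1-[(4R,5R)-3,4,5-tris(TBSO)-4-methylcyclohex-2-en-1-yl]pent-3-ene
Conditions: MOMCl, iPr2NEt, CH2Cl2, 0 °C → rt
Reagents that add atoms: chloromethyl methyl ether, COCCl
Why: Williamson-type acetalisation of the secondary alcohol under hindered amine base should place the one-carbon electrophile C1 on O2 without touching the enol silane.

**Step 9**
Reactants: 10 (E)-2-(methoxymethoxy)-1-[(4R,5R)-3,4,5-tris(TBSO)-4-methylcyclohex-2-en-1-yl]pent-3-ene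
Product: 12 (6R,7R)-6,7-bis(TBSO)-7-methyl-3-[(E)-prop-1-enyl]-3,4,4a,5,6,7-hexahydro-1H-isochromen-8(8aH)-one, via oxocarbenium triflate 11 (not isolated)
Conditions: TMSOTf (1.1 equiv), 2,6-di-tert-butyl-4-methylpyridine, CH2Cl2 (0.01 M), −78 → −40 °C; aq. NaHCO3
Reagents that add atoms: none
Why: TMSOTf silylates the terminal methoxy oxygen of the MOM ether and MeOSiMe3 departs, leaving the oxocarbenium ion 11 (O2=C1H2), which is attacked by C8a of the C8 silyl enol ether through a chair-like six-membered transition state; loss of the silyl group from the resulting silyloxocarbenium ion gives ketone 12. The closest known reaction type is the intramolecular Mukaiyama addition of a silyl enol ether to an acetal-derived oxocarbenium ion (silyl enol ether Prins cyclisation, the enol counterpart of the oxa-Pictet–Spengler reaction). The pyran ring is closed in the 6-(enolexo)-endo-trig mode, C1 and O2 of the electrophile ending inside the ring and C8 outside it. The new stereocentre C8a (and the ring fusion relative to C4a and C3) is not controlled and need not be, since C8a, C4a and C3 all become sp2 in steps 10 and 11. The step needs carbon–carbon bond formation at C8a only: this is secured by the quaternary C7, which leaves C8=C8a as the only possible enol silane, by the O2–C3–C4–C4a tether, which allows no ring but the six-membered one, and by fixing C1 on O2 beforehand, so that no free one-carbon electrophile can react intermolecularly. Ionisation of the acetal in preference to the allylic C3–O bond and survival of the enol silane should be secured by the low temperature and the hindered pyridine buffer.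

**Step 10**
Reactants: 12 (6R,7R)-6,7-bis(TBSO)-7-methyl-3-[(E)-prop-1-enyl]-3,4,4a,5,6,7-hexahydro-1H-isochromen-8(8aH)-one
Product: 13 (6R,7R)-6,7-bis(TBSO)-7-methyl-3-[(E)-prop-1-enyl]-3,4,6,7-tetrahydro-1H-isochromen-8(5H)-one
Conditions: IBX (1.3 equiv), DMSO, 65 °C
Reagents that add atoms: none
Why: IBX dehydrogenation should again be regiospecific, since C8a carries the only α-hydrogen of the C8 ketone, and gives the tetrasubstituted C4a=C8a enone while avoiding metal enolates that could expel the β-alkoxy group (O2 on C1).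

**Step 11**
Reactants: 13 (6R,7R)-6,7-bis(TBSO)-7-methyl-3-[(E)-prop-1-enyl]-3,4,6,7-tetrahydro-1H-isochromen-8(5H)-one
Product: 15 (6R,7R)-6,7-bis(TBSO)-7-methyl-3-[(E)-prop-1-enyl]-6,7-dihydro-1H-isochromen-8(5H)-one, via dienol silyl ether 14 (not isolated)
Conditions: TBSOTf, Et3N, CH2Cl2, −78 → 0 °C; volatiles removed; then DDQ (1.05 equiv), 2,6-lutidine, CH2Cl2, −40 °C
Reagents that add atoms: none
Why: soft enolisation should give the heteroannular dienol silyl ether (C8=C8a and C4a=C4), from which DDQ abstracts the C3 hydride (allylic and α to oxygen) as in the dienol ether to 4,6-dienone dehydrogenation; one equivalent at low temperature should spare C1–H of the product.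

**Step 12**
Reactants: 15 (6R,7R)-6,7-bis(TBSO)-7-methyl-3-[(E)-prop-1-enyl]-6,7-dihydro-1H-isochromen-8(5H)-one
Product: 16 (6R,7R)-6,7-dihydroxy-7-methyl-3-[(E)-prop-1-enyl]-6,7-dihydro-1H-isochromen-8(5H)-one
Conditions: HF·pyridine, pyridine/THF, 0 °C → rt
Reagents that add atoms: none
Why: fluoride-mediated desilylation under pyridine buffering should cleave both silyl ethers, the doubly vinylogous ester being stable to these mildly acidic conditions.

**Step 13**
Reactants: 16 (6R,7R)-6,7-dihydroxy-7-methyl-3-[(E)-prop-1-enyl]-6,7-dihydro-1H-isochromen-8(5H)-one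
Product: 17 (6R,7R)-6,7-dihydroxy-7-methyl-3-[(2S,3R)-3-methyloxiran-2-yl]-6,7-dihydro-1H-isochromen-8(5H)-one
Conditions: D-fructose-derived Shi ketone (30 mol%), Oxone (2KHSO5·KHSO4·K2SO4), K2CO3, Bu4NHSO4, MeCN/CH2(OMe)2/aq. Na2B4O7 buffer, 0 °C
Reagents that add atoms: potassium peroxymonosulfate, [K+].[O-]S(=O)(=O)OO
Why: Shi asymmetric epoxidation (chiral dioxirane) should take place at the E-propenyl group, the least electron-poor alkene, the other two being deactivated by push–pull conjugation with C8=O; both oxirane centres are set by catalyst control in the sense known for (R,R)-trans-β-methylstyrene oxide, which corresponds to (2S,3R) here.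

**Step 14**
Reactants: 18 2,4-dihydroxy-6-methylbenzoic acid (orsellinic acid)
Product: 19 tert-butyldimethylsilyl 2,4-bis(TBSO)-6-methylbenzoate
Conditions: TBSCl (3.5 equiv), imidazole, DMF, rt
Reagents that add atoms: tert-butyldimethylsilyl chloride, CC(C)(C)[Si](C)(C)Cl
Why: exhaustive silylation should mask both phenols and the acid, the silyl ester serving as a neutral precursor of the acid chloride.

**Step 15**
Reactants: 17 (6R,7R)-6,7-dihydroxy-7-methyl-3-[(2S,3R)-3-methyloxiran-2-yl]-6,7-dihydro-1H-isochromen-8(5H)-one; 19 tert-butyldimethylsilyl 2,4-bis(TBSO)-6-methylbenzoate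
Product: 21 (6R,7R)-7-hydroxy-7-methyl-3-[(2S,3R)-3-methyloxiran-2-yl]-8-oxo-5,6,7,8-tetrahydro-1H-isochromen-6-yl 2,4-bis(TBSO)-6-methylbenzoate, via acid chloride 20 (not isolated)
Conditions: 19, (COCl)2, DMF (cat.), CH2Cl2, 0 °C → rt, evaporation; then 17, DMAP, Et3N, CH2Cl2, 0 °C → rt
Reagents that add atoms: none
Why: the silyl ester should be converted by oxalyl chloride and catalytic DMF into the acid chloride under neutral conditions, and DMAP-catalysed acylation should occur at the secondary C6 hydroxyl only, the tertiary C7 hydroxyl being too hindered; no stereocentre is touched.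

**Step 16**
Reactants: 21 (6R,7R)-7-hydroxy-7-methyl-3-[(2S,3R)-3-methyloxiran-2-yl]-8-oxo-5,6,7,8-tetrahydro-1H-isochromen-6-yl 2,4-bis(TBSO)-6-methylbenzoate
Product: 22 (6R,7R)-7-hydroxy-7-methyl-3-[(2S,3R)-3-methyloxiran-2-yl]-8-oxo-5,6,7,8-tetrahydro-1H-isochromen-6-yl 2,4-dihydroxy-6-methylbenzoate
Conditions: Bu4NF, AcOH, THF, 0 °C
Reagents that add atoms: none
Why: buffered fluoride should cleave the two aryl silyl ethers without opening the epoxide, cleaving the hindered benzoate or generating an alkoxide next to the ketone.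

**Compound list**

1 | 2-methylcyclohexane-1,3-dione | CC1C(=O)CCCC1=O | starting material
2 | 2-hydroxy-2-methylcyclohexane-1,3-dione | CC1(O)C(=O)CCCC1=O | intermediate
3 | (2R,3R)-2,3-dihydroxy-2-methylcyclohexan-1-one (cis-diol) | O[C@@H]1CCCC(=O)[C@]1(C)O | intermediate
4 | (2R,3R)-2,3-bis(tert-butyldimethylsilyloxy)-2-methylcyclohexan-1-one | CC(C)(C)[Si](C)(C)O[C@@H]1CCCC(=O)[C@]1(C)O[Si](C)(C)C(C)(C)C | intermediate
5 | (5R,6R)-5,6-bis(tert-butyldimethylsilyloxy)-6-methylcyclohex-2-en-1-one | CC(C)(C)[Si](C)(C)O[C@@H]1CC=CC(=O)[C@]1(C)O[Si](C)(C)C(C)(C)C | intermediate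
6 | pent-3-yn-2-one | CC#CC(C)=O | starting material
7 | tert-butyldimethyl(pent-1-en-3-yn-2-yloxy)silane | CC#CC(=C)O[Si](C)(C)C(C)(C)C | intermediate
8 | 1-[(4R,5R)-3,4,5-tris(tert-butyldimethylsilyloxy)-4-methylcyclohex-2-en-1-yl]pent-3-yn-2-one (both epimers at ring C1) | CC(C)(C)[Si](C)(C)O[C@@H]1CC(CC(=O)C#CC)C=C(O[Si](C)(C)C(C)(C)C)[C@]1(C)O[Si](C)(C)C(C)(C)C | intermediate
9 | (E)-1-[(4R,5R)-3,4,5-tris(tert-butyldimethylsilyloxy)-4-methylcyclohex-2-en-1-yl]pent-3-en-2-ol (epimers at ring C1 and at the carbinol) | CC(C)(C)[Si](C)(C)O[C@@H]1CC(CC(O)/C=C/C)C=C(O[Si](C)(C)C(C)(C)C)[C@]1(C)O[Si](C)(C)C(C)(C)C | intermediate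
10 | (E)-2-(methoxymethoxy)-1-[(4R,5R)-3,4,5-tris(tert-butyldimethylsilyloxy)-4-methylcyclohex-2-en-1-yl]pent-3-ene (MOM ether of 9) | CC(C)(C)[Si](C)(C)O[C@@H]1CC(CC(OCOC)/C=C/C)C=C(O[Si](C)(C)C(C)(C)C)[C@]1(C)O[Si](C)(C)C(C)(C)C | intermediate
11 | oxocarbenium triflate from 10 (O-methylene oxonium on the side-chain oxygen, triflate counter-ion) | CC(C)(C)[Si](C)(C)O[C@@H]1CC(CC([O+]=C)/C=C/C)C=C(O[Si](C)(C)C(C)(C)C)[C@]1(C)O[Si](C)(C)C(C)(C)C.[O-]S(=O)(=O)C(F)(F)F | intermediate
12 | (6R,7R)-6,7-bis(tert-butyldimethylsilyloxy)-7-methyl-3-[(E)-prop-1-enyl]-3,4,4a,5,6,7-hexahydro-1H-isochromen-8(8aH)-one (isomers at C3, C4a and C8a) | CC(C)(C)[Si](C)(C)O[C@@H]1CC2CC(/C=C/C)OCC2C(=O)[C@]1(C)O[Si](C)(C)C(C)(C)C | intermediate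
13 | (6R,7R)-6,7-bis(tert-butyldimethylsilyloxy)-7-methyl-3-[(E)-prop-1-enyl]-3,4,6,7-tetrahydro-1H-isochromen-8(5H)-one (C3 epimers) | CC(C)(C)[Si](C)(C)O[C@@H]1CC2=C(COC(/C=C/C)C2)C(=O)[C@]1(C)O[Si](C)(C)C(C)(C)C | intermediate
14 | (6R,7R)-6,7,8-tris(tert-butyldimethylsilyloxy)-7-methyl-3-[(E)-prop-1-enyl]-3,5,6,7-tetrahydro-1H-isochromene (dienol silyl ether, double bonds C4=C4a and C8=C8a) | CC(C)(C)[Si](C)(C)O[C@@H]1CC2=CC(/C=C/C)OCC2=C(O[Si](C)(C)C(C)(C)C)[C@]1(C)O[Si](C)(C)C(C)(C)C | intermediate
15 | (6R,7R)-6,7-bis(tert-butyldimethylsilyloxy)-7-methyl-3-[(E)-prop-1-enyl]-6,7-dihydro-1H-isochromen-8(5H)-one | CC(C)(C)[Si](C)(C)O[C@@H]1CC2=C(COC(/C=C/C)=C2)C(=O)[C@]1(C)O[Si](C)(C)C(C)(C)C | intermediate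
16 | (6R,7R)-6,7-dihydroxy-7-methyl-3-[(E)-prop-1-enyl]-6,7-dihydro-1H-isochromen-8(5H)-one | O[C@@H]1CC2=C(COC(/C=C/C)=C2)C(=O)[C@]1(C)O | intermediate
17 | (6R,7R)-6,7-dihydroxy-7-methyl-3-[(2S,3R)-3-methyloxiran-2-yl]-6,7-dihydro-1H-isochromen-8(5H)-one | O[C@@H]1CC2=C(COC([C@H]3O[C@@H]3C)=C2)C(=O)[C@]1(C)O | intermediate
18 | 2,4-dihydroxy-6-methylbenzoic acid (orsellinic acid) | Cc1cc(O)cc(O)c1C(=O)O | starting material
19 | tert-butyldimethylsilyl 2,4-bis(tert-butyldimethylsilyloxy)-6-methylbenzoate | Cc1cc(O[Si](C)(C)C(C)(C)C)cc(O[Si](C)(C)C(C)(C)C)c1C(=O)O[Si](C)(C)C(C)(C)C | intermediate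
20 | 2,4-bis(tert-butyldimethylsilyloxy)-6-methylbenzoyl chloride | Cc1cc(O[Si](C)(C)C(C)(C)C)cc(O[Si](C)(C)C(C)(C)C)c1C(Cl)=O | intermediate
21 | (6R,7R)-7-hydroxy-7-methyl-3-[(2S,3R)-3-methyloxiran-2-yl]-8-oxo-5,6,7,8-tetrahydro-1H-isochromen-6-yl 2,4-bis(tert-butyldimethylsilyloxy)-6-methylbenzoate | Cc1cc(O[Si](C)(C)C(C)(C)C)cc(O[Si](C)(C)C(C)(C)C)c1C(=O)O[C@@H]1CC2=C(COC([C@H]3O[C@@H]3C)=C2)C(=O)[C@]1(C)O | intermediate
22 | (6R,7R)-7-hydroxy-7-methyl-3-[(2S,3R)-3-methyloxiran-2-yl]-8-oxo-5,6,7,8-tetrahydro-1H-isochromen-6-yl 2,4-dihydroxy-6-methylbenzoate | Cc1cc(O)cc(O)c1C(=O)O[C@@H]1CC2=C(COC([C@H]3O[C@@H]3C)=C2)C(=O)[C@]1(C)O | target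

**Step count.** Total: 16 steps. Longest linear sequence: 14 steps (steps 1–4, 6–13, 15 and 16).

**Steps most likely to fail**

Step 9 (key step). Ionisation of the allylic C3–O bond, or loss of the enol silane by protodesilylation, may outrun carbon–carbon bond formation. The fallback sets out from 9 and comes back to the route at 12; it gives up the C1–C8a closure. Mukaiyama aldol hydroxymethylation of the enol silane of 9 with aqueous formaldehyde and Yb(OTf)3 in THF should give the keto diol (5R,6R)-5,6-bis(tert-butyldimethylsilyloxy)-2-(hydroxymethyl)-3-[(E)-2-hydroxypent-3-en-1-yl]-6-methylcyclohexan-1-one F1. Dehydrative allylic etherification with catalytic Re2O7 in CH2Cl2, in which the primary hydroxyl captures the allyl cation at C3, should then close the same pyran ring at the O2–C3 bond and give 12.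

Step 11. Over-oxidation may consume material, because the 2H-pyran product is itself a hydride donor at C1, as may cycloaddition of DDQ to the dienol silyl ether. The fallback sets out from 13 and comes back at 15 and uses no hydride-abstracting oxidant. The dienol silyl ether 14 is made as before and brominated at C4 with N-bromosuccinimide in THF at −78 °C (γ-bromination of a dienol ether) to give (6R,7R)-4-bromo-6,7-bis(tert-butyldimethylsilyloxy)-7-methyl-3-[(E)-prop-1-enyl]-3,4,6,7-tetrahydro-1H-isochromen-8(5H)-one F2. Dehydrobromination with LiBr and Li2CO3 in DMF, for which C3–H is the only β-hydrogen, should then give 15.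

Step 13. Site selectivity may be poor (competing epoxidation of the C3=C4 enol ether), as may facial selectivity at the remote propenyl group. The fallback sets out from 16 and comes back at 17: biocatalytic epoxidation with a flavin-dependent styrene monooxygenase-type epoxidase, or an engineered cytochrome P450 monooxygenase, in whole cells under air with glucose as reductant, the variant being chosen for the (2S,3R)-epoxide. This fallback makes no new compound (F0).

**Further compounds**

F1 | step 9 | (5R,6R)-5,6-bis(tert-butyldimethylsilyloxy)-2-(hydroxymethyl)-3-[(E)-2-hydroxypent-3-en-1-yl]-6-methylcyclohexan-1-one | CC(C)(C)[Si](C)(C)O[C@@H]1CC(CC(O)/C=C/C)C(CO)C(=O)[C@]1(C)O[Si](C)(C)C(C)(C)C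
F2 | step 11 | (6R,7R)-4-bromo-6,7-bis(tert-butyldimethylsilyloxy)-7-methyl-3-[(E)-prop-1-enyl]-3,4,6,7-tetrahydro-1H-isochromen-8(5H)-one | CC(C)(C)[Si](C)(C)O[C@@H]1CC2=C(COC(/C=C/C)C2Br)C(=O)[C@]1(C)O[Si](C)(C)C(C)(C)C
F0 | step 13 | none | none
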